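## Retrosynthetic overview

1. All carbon comes from two cheap pieces, as in the polyketide pathway: methyl docosanoate 1 (the behenoyl starter unit) and 3-methylpentane-2,4-dione 2 (a C-methylated diketide).
2. Key disconnection, the only ring: the benzene ring is opened at the aldol bond of a methylated tetraketide. Forward, Claisen chain extension gives triketone 3, carboxylation gives triketo acid 4, C2→C7 aldol closure gives resorcylic acid 5, and loss of CO2 gives resorcinol 6. This is the alkylresorcinol-synthase sequence, run in one flask.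
3. The two remaining ring C–O bonds are disconnected as the two post-cyclisation hydroxylations: 6 → hydroxyquinone 7 (C–H oxidation para to OH) → aminoquinone 8 (oxidative amination of the last ring C–H) → target 9 (hydrolysis).
4. Ring order: one carbocycle, formed in step 1; nothing else is cyclic.

Assumption: the target has no stereocentre and no stereogenic double bond, so it is one achiral compound and no stereocontrol is needed.

## Route

Step 1
Reactants: 1 methyl docosanoate; 2 3-methylpentane-2,4-dione
Product: 6 5-henicosyl-2-methylbenzene-1,3-diol, via triketone 3 (not isolated), via triketo acid 4 (not isolated), via resorcylic acid 5 (not isolated)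
Conditions: 2 (2.2 equiv), LiN(iPr)2 (4.4 equiv), THF, 0 °C; 1 (1.0 equiv), 0 °C → rt; LiN(iPr)2 (2.5 equiv), −78 → 0 °C; CO2 (excess), −78 °C → rt; H2O, rt, 16 h (pH ≈ 8, LiHCO3-buffered); aq. HCl to pH 1, dioxane, 90 °C
Reagents that add atoms: none
Why: Proposed new method: the one-flask telescoping and the site of the third deprotonation are untested, but each event is a known β-polycarbonyl polyanion reaction (Claisen acylation of the diketone dianion at its terminal carbanion to give 3; kinetic deprotonation of 3 at the unhindered C1 methyl and C-carboxylation to give 4; intramolecular C2-to-C7 aldol condensation of 4, where the doubly activated C2 methylene is the only strong nucleophile, to give 5; thermal decarboxylation of the electron-rich β-resorcylic acid), the closest known reaction type being the biomimetic cyclisation of 3,5,7-triketo acids to resorcylic acids, and no stereocentre is formed.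

Step 2
Reactants: 6 5-henicosyl-2-methylbenzene-1,3-diol
Product: 7 5-henicosyl-3-hydroxy-2-methylcyclohexa-2,5-diene-1,4-dione
Conditions: ON(SO3K)2 (2.5 equiv), aq. KH2PO4, THF, methyltrioctylammonium chloride (5 mol %), rt
Reagents that add atoms: potassium nitrosodisulfonate ON(SO3K)2, [K+].[K+].[O]N(S(=O)(=O)[O-])S(=O)(=O)[O-]
Why: Teuber oxidation, in which the phenoxyl radical of the resorcinol is trapped by a second nitroxide at C4 (para to one OH; C4 and C6 are equivalent and C2 is blocked by methyl) and loss of HN(SO3K)2 gives the 2-hydroxy-1,4-benzoquinone, as known for other 2-substituted 5-alkylresorcinols; no stereocentre is formed.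

Step 3
Reactants: 7 5-henicosyl-3-hydroxy-2-methylcyclohexa-2,5-diene-1,4-dione
Product: 9 2-henicosyl-3,6-dihydroxy-5-methylcyclohexa-2,5-diene-1,4-dione, via aminoquinone 8 (not isolated)
Conditions: MeNH2 (40% aq., 6 equiv), EtOH/THF, air, rt, 12 h; concentrate; 6 M H2SO4, dioxane, 90 °C
Reagents that add atoms: water, O
Why: Oxidative amination followed by vinylogous amide hydrolysis, in which methylamine adds in conjugate fashion to C6 of 7 (the only unsubstituted ring carbon, β to the C4 carbonyl), air re-oxidises the adduct to 8, and aqueous acid exchanges the amino group for hydroxyl (any amine that also replaces the existing OH is hydrolysed back in the same operation); no stereocentre is formed.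

## Compound list

1 | methyl docosanoate (methyl behenate) | CCCCCCCCCCCCCCCCCCCCCC(=O)OC | starting material
2 | 3-methylpentane-2,4-dione | CC(=O)C(C)C(C)=O | starting material
3 | 3-methylheptacosane-2,4,6-trione (racemic at C3, in equilibrium with its enols) | CCCCCCCCCCCCCCCCCCCCCC(=O)CC(=O)C(C)C(C)=O | intermediate
4 | 4-methyl-3,5,7-trioxooctacosanoic acid (racemic at C4, in equilibrium with its enols) | CCCCCCCCCCCCCCCCCCCCCC(=O)CC(=O)C(C)C(=O)CC(=O)O | intermediate
5 | 6-henicosyl-2,4-dihydroxy-3-methylbenzoic acid | CCCCCCCCCCCCCCCCCCCCCc1cc(O)c(C)c(O)c1C(=O)O | intermediate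
6 | 5-henicosyl-2-methylbenzene-1,3-diol | CCCCCCCCCCCCCCCCCCCCCc1cc(O)c(C)c(O)c1 | intermediate
7 | 5-henicosyl-3-hydroxy-2-methylcyclohexa-2,5-diene-1,4-dione | CCCCCCCCCCCCCCCCCCCCCC1=CC(=O)C(C)=C(O)C1=O | intermediate
8 | 2-henicosyl-6-hydroxy-5-methyl-3-(methylamino)cyclohexa-2,5-diene-1,4-dione | CCCCCCCCCCCCCCCCCCCCCC1=C(NC)C(=O)C(C)=C(O)C1=O | intermediate
9 | 2-henicosyl-3,6-dihydroxy-5-methylcyclohexa-2,5-diene-1,4-dione (achiral) | CCCCCCCCCCCCCCCCCCCCCC1=C(O)C(=O)C(C)=C(O)C1=O | target

## Step count and risks

Total steps: 3. Longest linear sequence: 3 steps (1 and 2 → 6 → 7 → 9).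

Steps most likely to fail, most risky first:

**Step 1.** The risks are:
- incomplete Claisen acylation by an enolisable fatty ester;
- third deprotonation of 3 at C7 (chain methylene) instead of C1, which would give a regioisomeric acid and, after closure, 4-icosyl-5,6-dimethylresorcinol;
- pyrone formation from 4 competing with the aldol closure.

Fallback, setting out from 1 and coming back at 6: the ring is closed by a Michael–Claisen annulation instead of an open-chain tetraketide aldol. Reduction of 1 with iBu2AlH (toluene, −78 °C) gives docosanal F1. Horner–Wadsworth–Emmons olefination with diethyl (2-oxobutyl)phosphonate and NaH in THF gives (E)-hexacos-4-en-3-one F2. Dimethyl malonate with NaOMe in refluxing MeOH adds to give dimethyl 2-(3-oxohexacosan-5-yl)propanedioate F3, which closes in the same pot to methyl 2-henicosyl-5-methyl-4,6-dioxocyclohexane-1-carboxylate F4. Aqueous NaOH and then HCl give 2-henicosyl-5-methyl-4,6-dioxocyclohexane-1-carboxylic acid F5, which loses CO2 on warming to give 5-henicosyl-2-methylcyclohexane-1,3-dione F6. Dehydrogenation over Pd/C in refluxing mesitylene then gives 6.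

**Step 3.** The risks are that the hydroxyquinone anion is a sluggish Michael acceptor, that amine-mediated dimerisation competes, and that the aminoquinone hydrolyses slowly.

Fallback, setting out from 7 and coming back at 9: the last oxygen is brought in by acid-catalysed acetoxylation instead of amine addition. Thiele–Winter reaction (Ac2O, cat. H2SO4 or BF3·OEt2, 25–50 °C) acetylates the hydroxyl and adds acetate at C6, giving 3-henicosyl-6-methylbenzene-1,2,4,5-tetrayl tetraacetate F7. NaOH in aqueous MeOH under N2 gives 3-henicosyl-6-methylbenzene-1,2,4,5-tetrol F8. Admitting air and acidifying then gives 9 by autoxidation.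

**Step 2.** The risks are poor contact between the waxy resorcinol and the aqueous radical salt, and oxidative dimerisation.

Fallback, setting out from 6 and coming back at 7: the oxygen is installed by formylation and oxygen insertion instead of radical oxidation. Vilsmeier formylation (POCl3, DMF, then H2O) gives 6-henicosyl-2,4-dihydroxy-3-methylbenzaldehyde F9. Dakin oxidation (H2O2 1.05 equiv, aq. NaOH, THF, N2, 0 °C) gives 6-henicosyl-3-methylbenzene-1,2,4-triol F10. Shaking the acidified solution with air then oxidises the triol to 7.

## Further compounds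

F1 | step 1 | docosanal | CCCCCCCCCCCCCCCCCCCCCC=O
F2 | step 1 | (E)-hexacos-4-en-3-one | CCCCCCCCCCCCCCCCCCCCC/C=C/C(=O)CC
F3 | step 1 | dimethyl 2-(3-oxohexacosan-5-yl)propanedioate (racemic) | CCCCCCCCCCCCCCCCCCCCCC(CC(=O)CC)C(C(=O)OC)C(=O)OC
F4 | step 1 | methyl 2-henicosyl-5-methyl-4,6-dioxocyclohexane-1-carboxylate (mixture of stereoisomers and enol forms) | CCCCCCCCCCCCCCCCCCCCCC1CC(=O)C(C)C(=O)C1C(=O)OC
F5 | step 1 | 2-henicosyl-5-methyl-4,6-dioxocyclohexane-1-carboxylic acid (mixture of stereoisomers and enol forms) | CCCCCCCCCCCCCCCCCCCCCC1CC(=O)C(C)C(=O)C1C(=O)O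
F6 | step 1 | 5-henicosyl-2-methylcyclohexane-1,3-dione (mixture of stereoisomers and enol forms) | CCCCCCCCCCCCCCCCCCCCCC1CC(=O)C(C)C(=O)C1
F7 | step 3 | 3-henicosyl-6-methylbenzene-1,2,4,5-tetrayl tetraacetate | CCCCCCCCCCCCCCCCCCCCCc1c(OC(C)=O)c(OC(C)=O)c(C)c(OC(C)=O)c1OC(C)=O
F8 | step 3 | 3-henicosyl-6-methylbenzene-1,2,4,5-tetrol | CCCCCCCCCCCCCCCCCCCCCc1c(O)c(O)c(C)c(O)c1O
F9 | step 2 | 6-henicosyl-2,4-dihydroxy-3-methylbenzaldehyde | CCCCCCCCCCCCCCCCCCCCCc1cc(O)c(C)c(O)c1C=O
F10 | step 2 | 6-henicosyl-3-methylbenzene-1,2,4-triol | CCCCCCCCCCCCCCCCCCCCCc1cc(O)c(C)c(O)c1O
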